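**Plan**
- Cuts: the Z-alkene goes back to an alkyne, and the C3'–C(sp) bond to a Sonogashira coupling on a 3'-bromoflavanone. Ring C is then cut at O1–C8a and C4–C4a in one operation, the C2–C3 bond by an acetate aldol, and the C5'–prenyl bond by an aromatic Claisen rearrangement.
- Enabling feature: ring A meets ring C only through the adjacent carbons C8a (bonded to O1) and C4a (bonded to C4), which are the two termini of an aryne. O5, on the carbon next to C4a, polarises this 3,5-dioxygenated aryne so that oxygen adds at C8a and the carbanion arises at C4a.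
- Forward order: rings A and B are bought (phloroglucinol, 3-bromo-4-hydroxybenzaldehyde). Ring A becomes an ortho-silylaryl triflate; ring B is prenylated, methylated and extended by C3–C4. Ring C, the only ring built, closes in step 12, and the hydroxymethylbutenyl side chain is attached last.
- Stereochemistry: C2 (S) is set by a catalytic asymmetric Mukaiyama aldol (step 9) and only carried along afterwards. The Z-alkene comes from syn semihydrogenation of the alkyne (step 15).

Key step: step 12

Assumption: the antipode of the binaphthyl ligand in step 9 is the one whose titanium complex leaves the Si face of an aromatic aldehyde open. Both antipodes are equally accessible, and the sense is to be confirmed on the hydroxy ester of step 9 before material is carried on.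

**Step 1**
Reactants: 1 phloroglucinol
Product: 2 3,5-bis(methoxymethoxy)phenol
Conditions: MOMCl (2.0 equiv), i-Pr2NEt (2.2 equiv), DMF, 0 °C to rt
Reagents that add atoms: chloromethyl methyl ether (MOMCl), COCCl
Why: Williamson-type O-alkylation of the symmetric triphenol with two equivalents of MOMCl should give a statistical mixture from which the bis-ether is separated by chromatography, the mono-ether being resubmitted.

**Step 2**
Reactants: 2 3,5-bis(methoxymethoxy)phenol
Product: 3 2-bromo-3,5-bis(methoxymethoxy)phenol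
Conditions: NBS (1.0 equiv), CH2Cl2, −78 °C to 0 °C
Reagents that add atoms: N-bromosuccinimide, O=C1CCC(=O)N1Br
Why: Electrophilic aromatic bromination; all free positions are activated, but the two equivalent carbons beside the free hydroxyl are less crowded than C4 between two MOM ethers and profit from hydrogen-bonded delivery of NBS in a non-polar solvent, so the ortho-bromophenol should dominate and the C4 isomer is removed by chromatography.

**Step 3**
Reactants: 3 2-bromo-3,5-bis(methoxymethoxy)phenol
Product: 4 [2-bromo-3,5-bis(methoxymethoxy)phenoxy]trimethylsilane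
Conditions: (Me3Si)2NH, THF, 70 °C; evaporation
Reagents that add atoms: hexamethyldisilazane, C[Si](C)(C)N[Si](C)(C)C
Why: O-silylation of a phenol with hexamethyldisilazane gives only a volatile by-product, so the moisture-sensitive aryl silyl ether is obtained by evaporation and used crude.

**Step 4**
Reactants: 4 [2-bromo-3,5-bis(methoxymethoxy)phenoxy]trimethylsilane
Product: 7 3,5-bis(methoxymethoxy)-2-(trimethylsilyl)phenyl trifluoromethanesulfonate, via aryllithium 5 (not isolated), via lithium phenoxide 6 (not isolated)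
Conditions: n-BuLi (1.1 equiv), THF, −78 °C; then Tf2O (1.2 equiv), −78 °C
Reagents that add atoms: trifluoromethanesulfonic anhydride, O=S(=O)(OS(=O)(=O)C(F)(F)F)C(F)(F)F
Why: Bromine–lithium exchange outruns MOM-directed deprotonation at −78 °C, aryllithium 5 undergoes the retro-Brook shift of silicon from O to C, and phenoxide 6 is triflated in the same flask, the standard entry to ortho-silylaryl triflates.

**Step 5**
Reactants: 8 3-bromo-4-hydroxybenzaldehyde, 9 3-chloro-3-methylbut-1-yne
Product: 10 3-bromo-4-[(2-methylbut-3-yn-2-yl)oxy]benzaldehyde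
Conditions: CuCl2·2H2O (1 mol %), DBU, MeCN, 0 °C
Reagents that add atoms: none
Why: Copper-catalysed propargylic substitution of a tertiary propargylic chloride by a phenol works best with acidic, electron-poor phenols such as 8 and avoids the elimination seen under forcing Williamson conditions.

**Step 6**
Reactants: 10 3-bromo-4-[(2-methylbut-3-yn-2-yl)oxy]benzaldehyde
Product: 11 3-bromo-4-[(2-methylbut-3-en-2-yl)oxy]benzaldehyde
Conditions: H2 (1 atm), Pd/CaCO3 poisoned with Pb(OAc)2 (Lindlar catalyst), quinoline, EtOAc, rt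
Reagents that add atoms: none
Why: Lindlar semihydrogenation should stop at the terminal alkene and leave the aldehyde and the aryl bromide untouched, which also prevents the chromene formation that heating of the propargyl ether would cause.

**Step 7**
Reactants: 11 3-bromo-4-[(2-methylbut-3-en-2-yl)oxy]benzaldehyde
Product: 13 3-bromo-4-hydroxy-5-(3-methylbut-2-en-1-yl)benzaldehyde, via ortho-dienone 12 (not isolated)
Conditions: N,N-diethylaniline, 140 °C
Reagents that add atoms: none
Why: Aromatic Claisen rearrangement; the [3,3] shift transposes the 1,1-dimethylallyl group into a linear prenyl group at C5, the only ortho carbon that bears hydrogen, dienone 12 rearomatises by tautomerisation, and the basic solvent suppresses acid-catalysed chroman formation.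

**Step 8**
Reactants: 13 3-bromo-4-hydroxy-5-(3-methylbut-2-en-1-yl)benzaldehyde
Product: 14 3-bromo-4-methoxy-5-(3-methylbut-2-en-1-yl)benzaldehyde
Conditions: MeI, K2CO3, DMF, rt
Reagents that add atoms: iodomethane, CI
Why: Williamson methylation of the phenoxide installs the 4'-methyl ether of the target and removes the hydroxyl that could otherwise cyclise onto the prenyl group.

**Step 9**
Reactants: 14 3-bromo-4-methoxy-5-(3-methylbut-2-en-1-yl)benzaldehyde, 15 1-methoxy-1-(trimethylsilyloxy)ethene
Product: 17 methyl (3S)-3-[3-bromo-4-methoxy-5-(3-methylbut-2-en-1-yl)phenyl]-3-hydroxypropanoate, via silyl aldol adduct 16 (not isolated)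
Conditions: Ti(Oi-Pr)4 (3 mol %), Schiff base of 2-amino-2'-hydroxy-1,1'-binaphthyl and 3-bromo-5-tert-butylsalicylaldehyde (3 mol %), 3,5-di-tert-butylsalicylic acid (3 mol %), Et2O, −10 °C; then 1 M HCl, THF, 0 °C
Reagents that add atoms: none
Why: Catalytic asymmetric acetate Mukaiyama aldol, a reaction type that is highly selective for aromatic aldehydes; the chiral titanium chelate binds the aldehyde and blocks its Re face, attack on the Si face sets C2 as S, and silyl transfer gives 16, which is hydrolysed in the work-up.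

**Step 10**
Reactants: 17 methyl (3S)-3-[3-bromo-4-methoxy-5-(3-methylbut-2-en-1-yl)phenyl]-3-hydroxypropanoate
Product: 18 (3S)-3-[3-bromo-4-methoxy-5-(3-methylbut-2-en-1-yl)phenyl]-3-hydroxy-N-methoxy-N-methylpropanamide
Conditions: MeNHOMe·HCl (2.5 equiv), i-PrMgCl (6 equiv), THF, −20 °C to 0 °C; aq NH4Cl
Reagents that add atoms: N,O-dimethylhydroxylamine hydrochloride, CNOC.Cl
Why: Weinreb amidation of an ester with the chloromagnesium amide is routine on unprotected beta-hydroxy esters, and the low temperature should prevent retro-aldol cleavage and bromine–magnesium exchange, so C2 is not touched.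

**Step 11**
Reactants: 18 (3S)-3-[3-bromo-4-methoxy-5-(3-methylbut-2-en-1-yl)phenyl]-3-hydroxy-N-methoxy-N-methylpropanamide
Product: 19 (3S)-3-[3-bromo-4-methoxy-5-(3-methylbut-2-en-1-yl)phenyl]-N-methoxy-N-methyl-3-[(trimethylsilyl)oxy]propanamide
Conditions: TMSCl, imidazole, CH2Cl2, 0 °C; filtration through Et3N-deactivated silica
Reagents that add atoms: chlorotrimethylsilane, C[Si](C)(C)Cl
Why: Standard O-silylation stores the C2 oxygen as a neutral, proton-free alkoxide precursor that fluoride releases quickly.

**Step 12**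
Reactants: 7 3,5-bis(methoxymethoxy)-2-(trimethylsilyl)phenyl trifluoromethanesulfonate, 19 (3S)-3-[3-bromo-4-methoxy-5-(3-methylbut-2-en-1-yl)phenyl]-N-methoxy-N-methyl-3-[(trimethylsilyl)oxy]propanamide
Product: 24 (2S)-2-[3-bromo-4-methoxy-5-(3-methylbut-2-en-1-yl)phenyl]-5,7-bis(methoxymethoxy)-2,3-dihydro-4H-chromen-4-one, via benzyne 20 (not isolated), via potassium alkoxide 21 (not isolated), via aryl anion 22 (not isolated), via tetrahedral adduct 23 (not isolated)
Conditions: KF (3.5 equiv), 18-crown-6 (3.5 equiv), THF, 0 °C, 7 (1.2 equiv) added over 2 h, then rt; AcOH, 0 °C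
Reagents that add atoms: none
Why: Proposed new method: fluoride attacks the C–SiMe3 group of 7 and, with departure of triflate, unmasks aryne 20, and it also desilylates 19 to alkoxide 21 in THF, a medium that offers neither O–H nor acidic C–H bonds. Alkoxide 21 adds to the aryne terminus remote from the neighbouring MOM ether, which forms O1–C8a and leaves the charge of aryl anion 22 on C4a next to the electron-withdrawing O5; this regioselectivity is the one selectivity the step needs, and the O5 substituent secures it through the distortion and polarisation typical of 3-alkoxyarynes. Anion 22 then attacks the amide carbonyl in a 6-exo-trig closure that forms C4–C4a and completes ring C. The N-methoxy-N-methylamide is preferred to an alkyl ester because adduct 23 cannot expel its amide nucleofuge before the acetic acid quench, so neither the ketone nor a liberated alkoxide base is exposed to basic conditions and ring opening to the chalcone (the racemisation path) is shut off, and because its weakly acidic C3 protons slow retro-aldol cleavage of 21, beta-elimination and the competing C3-to-C4a proton transfer. The closest known reaction types are the fluoride-triggered annulation of arynes with ortho-hydroxybenzoate esters to xanthones, the insertion of arynes into the amide bond of beta-lactams to give 2,3-dihydroquinolin-4-ones, and the Parham cyclisation of ortho-metallated aryl ethers onto Weinreb amides. No lasting stereocentre is created (C4 of 23 becomes the carbonyl carbon) and none of the four bonds at C2 is touched, so the S configuration of 19 should pass unchanged into 24.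

**Step 13**
Reactants: 24 (2S)-2-[3-bromo-4-methoxy-5-(3-methylbut-2-en-1-yl)phenyl]-5,7-bis(methoxymethoxy)-2,3-dihydro-4H-chromen-4-one
Product: 25 (2S)-2-[3-bromo-4-methoxy-5-(3-methylbut-2-en-1-yl)phenyl]-5,7-dihydroxy-2,3-dihydro-4H-chromen-4-one
Conditions: HCl (about 1 M) in MeOH, 40 °C
Reagents that add atoms: none
Why: Acid-catalysed acetal exchange with methanol removes both MOM groups before the acid-labile tertiary alcohol is introduced; the prenyl alkene and the aryl methyl ether usually withstand dilute methanolic HCl in prenylflavonoid work, and the 4'-methoxy group, twisted out of plane by its two ortho neighbours, gives little help to ionisation of the C2–O1 bond.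

**Step 14**
Reactants: 25 (2S)-2-[3-bromo-4-methoxy-5-(3-methylbut-2-en-1-yl)phenyl]-5,7-dihydroxy-2,3-dihydro-4H-chromen-4-one, 26 2-methylbut-3-yn-2-ol
Product: 27 (2S)-5,7-dihydroxy-2-[3-(3-hydroxy-3-methylbut-1-yn-1-yl)-4-methoxy-5-(3-methylbut-2-en-1-yl)phenyl]-2,3-dihydro-4H-chromen-4-one
Conditions: 26 (1.5 equiv), Pd(PhCN)2Cl2 (3 mol %), P(t-Bu)3 (6 mol %), CuI (2 mol %), i-Pr2NH (4 equiv), dioxane, rt, degassed
Reagents that add atoms: none
Why: Sonogashira coupling; the bulky electron-rich phosphine lets zerovalent palladium insert into the electron-rich aryl bromide at room temperature, free phenols are tolerated, and a secondary amine at this temperature should not open ring C, since the 7-phenolate lowers the acidity of C3–H and the 4'-methyl ether rules out a quinone methide pathway.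

**Step 15**
Reactants: 27 (2S)-5,7-dihydroxy-2-[3-(3-hydroxy-3-methylbut-1-yn-1-yl)-4-methoxy-5-(3-methylbut-2-en-1-yl)phenyl]-2,3-dihydro-4H-chromen-4-one
Product: 28 (2S)-5,7-dihydroxy-2-{3-[(1Z)-3-hydroxy-3-methylbut-1-en-1-yl]-4-methoxy-5-(3-methylbut-2-en-1-yl)phenyl}-2,3-dihydro-4H-chromen-4-one (CNP0223123.2)
Conditions: H2 (1 atm), Pd/CaCO3 poisoned with Pb(OAc)2 (Lindlar catalyst), quinoline, EtOAc, rt, stopped after one equivalent of H2
Reagents that add atoms: none
Why: Lindlar semihydrogenation delivers both hydrogens to one face of the alkyne and so sets the Z-alkene, while the trisubstituted prenyl alkene and the ketone are inert and the neutral medium spares the tertiary allylic alcohol and C2.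

**Compound list**
1 | phloroglucinol | Oc1cc(O)cc(O)c1 | starting material
2 | 3,5-bis(methoxymethoxy)phenol | COCOc1cc(O)cc(OCOC)c1 | intermediate
3 | 2-bromo-3,5-bis(methoxymethoxy)phenol | Oc1cc(OCOC)cc(OCOC)c1Br | intermediate
4 | [2-bromo-3,5-bis(methoxymethoxy)phenoxy]trimethylsilane | C[Si](C)(C)Oc1cc(OCOC)cc(OCOC)c1Br | intermediate
5 | 2,4-bis(methoxymethoxy)-6-(trimethylsilyloxy)phenyllithium | C[Si](C)(C)Oc1cc(OCOC)cc(OCOC)c1[Li] | intermediate
6 | lithium 3,5-bis(methoxymethoxy)-2-(trimethylsilyl)phenoxide | [Li+].[O-]c1cc(OCOC)cc(OCOC)c1[Si](C)(C)C | intermediate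
7 | 3,5-bis(methoxymethoxy)-2-(trimethylsilyl)phenyl trifluoromethanesulfonate | COCOc1cc(OCOC)c([Si](C)(C)C)c(OS(=O)(=O)C(F)(F)F)c1 | intermediate
8 | 3-bromo-4-hydroxybenzaldehyde | O=Cc1ccc(O)c(Br)c1 | starting material
9 | 3-chloro-3-methylbut-1-yne | CC(C)(Cl)C#C | starting material
10 | 3-bromo-4-[(2-methylbut-3-yn-2-yl)oxy]benzaldehyde | O=Cc1ccc(OC(C)(C)C#C)c(Br)c1 | intermediate
11 | 3-bromo-4-[(2-methylbut-3-en-2-yl)oxy]benzaldehyde | O=Cc1ccc(OC(C)(C)C=C)c(Br)c1 | intermediate
12 | 5-bromo-3-(3-methylbut-2-en-1-yl)-4-oxocyclohexa-1,5-diene-1-carbaldehyde (racemic) | O=CC1=CC(CC=C(C)C)C(=O)C(Br)=C1 | intermediate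
13 | 3-bromo-4-hydroxy-5-(3-methylbut-2-en-1-yl)benzaldehyde | O=Cc1cc(Br)c(O)c(CC=C(C)C)c1 | intermediate
14 | 3-bromo-4-methoxy-5-(3-methylbut-2-en-1-yl)benzaldehyde | O=Cc1cc(Br)c(OC)c(CC=C(C)C)c1 | intermediate
15 | 1-methoxy-1-(trimethylsilyloxy)ethene | C=C(OC)O[Si](C)(C)C | starting material
16 | methyl (3S)-3-[3-bromo-4-methoxy-5-(3-methylbut-2-en-1-yl)phenyl]-3-[(trimethylsilyl)oxy]propanoate | COc1c(Br)cc([C@@H](O[Si](C)(C)C)CC(=O)OC)cc1CC=C(C)C | intermediate
17 | methyl (3S)-3-[3-bromo-4-methoxy-5-(3-methylbut-2-en-1-yl)phenyl]-3-hydroxypropanoate | COc1c(Br)cc([C@@H](O)CC(=O)OC)cc1CC=C(C)C | intermediate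
18 | (3S)-3-[3-bromo-4-methoxy-5-(3-methylbut-2-en-1-yl)phenyl]-3-hydroxy-N-methoxy-N-methylpropanamide | COc1c(Br)cc([C@@H](O)CC(=O)N(C)OC)cc1CC=C(C)C | intermediate
19 | (3S)-3-[3-bromo-4-methoxy-5-(3-methylbut-2-en-1-yl)phenyl]-N-methoxy-N-methyl-3-[(trimethylsilyl)oxy]propanamide | COc1c(Br)cc([C@@H](O[Si](C)(C)C)CC(=O)N(C)OC)cc1CC=C(C)C | intermediate
20 | 3,5-bis(methoxymethoxy)benzyne | COCOC1=CC(OCOC)=CC#C1 | intermediate
21 | potassium alkoxide of 18 | COc1c(Br)cc([C@@H]([O-])CC(=O)N(C)OC)cc1CC=C(C)C.[K+] | intermediate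
22 | potassium 2-{(1S)-1-aryl-3-[methoxy(methyl)amino]-3-oxopropoxy}-4,6-bis(methoxymethoxy)phenide (charge on C4a) | COc1c(Br)cc([C@@H](Oc2cc(OCOC)cc(OCOC)[c-]2)CC(=O)N(C)OC)cc1CC=C(C)C.[K+] | intermediate
23 | potassium (2S)-2-aryl-4-[methoxy(methyl)amino]-5,7-bis(methoxymethoxy)chroman-4-olate (C4 undefined) | COc1c(Br)cc([C@@H]2CC([O-])(N(C)OC)c3c(OCOC)cc(OCOC)cc3O2)cc1CC=C(C)C.[K+] | intermediate
24 | (2S)-2-[3-bromo-4-methoxy-5-(3-methylbut-2-en-1-yl)phenyl]-5,7-bis(methoxymethoxy)-2,3-dihydro-4H-chromen-4-one | COc1c(Br)cc([C@@H]2CC(=O)c3c(OCOC)cc(OCOC)cc3O2)cc1CC=C(C)C | intermediate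
25 | (2S)-2-[3-bromo-4-methoxy-5-(3-methylbut-2-en-1-yl)phenyl]-5,7-dihydroxy-2,3-dihydro-4H-chromen-4-one | COc1c(Br)cc([C@@H]2CC(=O)c3c(O)cc(O)cc3O2)cc1CC=C(C)C | intermediate
26 | 2-methylbut-3-yn-2-ol | CC(C)(O)C#C | starting material
27 | (2S)-5,7-dihydroxy-2-[3-(3-hydroxy-3-methylbut-1-yn-1-yl)-4-methoxy-5-(3-methylbut-2-en-1-yl)phenyl]-2,3-dihydro-4H-chromen-4-one | COc1c(C#CC(C)(C)O)cc([C@@H]2CC(=O)c3c(O)cc(O)cc3O2)cc1CC=C(C)C | intermediate
28 | (2S)-5,7-dihydroxy-2-{3-[(1Z)-3-hydroxy-3-methylbut-1-en-1-yl]-4-methoxy-5-(3-methylbut-2-en-1-yl)phenyl}-2,3-dihydro-4H-chromen-4-one (CNP0223123.2) | COc1c(/C=C\C(C)(C)O)cc([C@@H]2CC(=O)c3c(O)cc(O)cc3O2)cc1CC=C(C)C | target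

**Step count**
Total step count: 15. Longest linear sequence: 11 (steps 5 to 15). The ring A branch (steps 1 to 4) joins at step 12.

**Steps most likely to fail**

1. Step 12.
 - What may go wrong: the aryl anion may take a proton (from C3 or from traces of water) faster than it reaches the carbonyl. The free alkoxide may fragment by retro-aldol cleavage before it meets the aryne. The aryne may be consumed by the prenyl group in an ene reaction.
 - Fallback: known chemistry that makes the same two bonds one after the other. It sets out from aldehyde 14 and phenol 2 and comes back at 24.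
 - Steps 9 and 10 are repeated on 14 with the mirror-image ligand. This gives methyl (3R)-3-[3-bromo-4-methoxy-5-(3-methylbut-2-en-1-yl)phenyl]-3-[(trimethylsilyl)oxy]propanoate F1 (hydrolysed in the work-up), methyl (3R)-3-[3-bromo-4-methoxy-5-(3-methylbut-2-en-1-yl)phenyl]-3-hydroxypropanoate F2, and then (3R)-3-[3-bromo-4-methoxy-5-(3-methylbut-2-en-1-yl)phenyl]-3-hydroxy-N-methoxy-N-methylpropanamide F3.
 - Phenol 2 is iodinated with NIS to 2-iodo-3,5-bis(methoxymethoxy)phenol F4.
 - Mitsunobu etherification of F3 with F4 (PPh3, DIAD, toluene, 0 °C) forms O1–C8a with inversion and gives (3S)-3-[3-bromo-4-methoxy-5-(3-methylbut-2-en-1-yl)phenyl]-3-[2-iodo-3,5-bis(methoxymethoxy)phenoxy]-N-methoxy-N-methylpropanamide F5.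
 - Iodine–magnesium exchange (i-PrMgCl·LiCl, THF, −40 °C) leaves the ring B bromide alone. Parham-type cyclisation of the arylmagnesium onto the Weinreb amide then forms C4–C4a and delivers 24.

2. Step 14.
 - What may go wrong: oxidative addition of the electron-rich, ortho-substituted bromide may be sluggish. The alkyne may homocouple. The amine may erode C2 by reversible opening of ring C.
 - Fallback: the side chain is brought in with its Z geometry already set and without an amine. It sets out from 26 and 25 and comes back at target 28, so step 15 also drops out.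
 - Double deprotonation of 26 (n-BuLi, 2 equiv) and treatment with Bu3SnCl gives 2-methyl-4-(tributylstannyl)but-3-yn-2-ol F8.
 - Hydrozirconation with Cp2Zr(H)Cl followed by protonolysis gives (Z)-2-methyl-4-(tributylstannyl)but-3-en-2-ol F9.
 - Stille coupling of F9 with 25 (Pd2(dba)3, P(t-Bu)3, CsF, dioxane, rt) proceeds with retention of alkene geometry and should give 28.

3. Step 9.
 - What may go wrong: facial selectivity may be poor or turnover slow with the 3,4,5-trisubstituted aldehyde.
 - Fallback: the centre is set by reduction instead of by C–C bond formation. It sets out from 14 and comes back at 18, bypassing steps 9 and 10.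
 - Addition of the lithium enolate of N-methoxy-N-methylacetamide (LDA, THF, −78 °C) to 14 gives racemic 3-[3-bromo-4-methoxy-5-(3-methylbut-2-en-1-yl)phenyl]-3-hydroxy-N-methoxy-N-methylpropanamide F6.
 - Dess–Martin periodinane gives 3-[3-bromo-4-methoxy-5-(3-methylbut-2-en-1-yl)phenyl]-N-methoxy-N-methyl-3-oxopropanamide F7.
 - Asymmetric transfer hydrogenation with RuCl[(S,S)-TsDPEN](p-cymene) in HCO2H/Et3N reduces aryl ketones to the S carbinols and leaves the prenyl alkene and the bromide alone. It should give 18.

**Further compounds**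
F1 | step 12 | methyl (3R)-3-[3-bromo-4-methoxy-5-(3-methylbut-2-en-1-yl)phenyl]-3-[(trimethylsilyl)oxy]propanoate | COc1c(Br)cc([C@H](O[Si](C)(C)C)CC(=O)OC)cc1CC=C(C)C
F2 | step 12 | methyl (3R)-3-[3-bromo-4-methoxy-5-(3-methylbut-2-en-1-yl)phenyl]-3-hydroxypropanoate | COc1c(Br)cc([C@H](O)CC(=O)OC)cc1CC=C(C)C
F3 | step 12 | (3R)-3-[3-bromo-4-methoxy-5-(3-methylbut-2-en-1-yl)phenyl]-3-hydroxy-N-methoxy-N-methylpropanamide | COc1c(Br)cc([C@H](O)CC(=O)N(C)OC)cc1CC=C(C)C
F4 | step 12 | 2-iodo-3,5-bis(methoxymethoxy)phenol | Oc1cc(OCOC)cc(OCOC)c1I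
F5 | step 12 | (3S)-3-[3-bromo-4-methoxy-5-(3-methylbut-2-en-1-yl)phenyl]-3-[2-iodo-3,5-bis(methoxymethoxy)phenoxy]-N-methoxy-N-methylpropanamide | COc1c(Br)cc([C@@H](Oc2cc(OCOC)cc(OCOC)c2I)CC(=O)N(C)OC)cc1CC=C(C)C
F6 | step 9 | racemic 3-[3-bromo-4-methoxy-5-(3-methylbut-2-en-1-yl)phenyl]-3-hydroxy-N-methoxy-N-methylpropanamide | COc1c(Br)cc(C(O)CC(=O)N(C)OC)cc1CC=C(C)C
F7 | step 9 | 3-[3-bromo-4-methoxy-5-(3-methylbut-2-en-1-yl)phenyl]-N-methoxy-N-methyl-3-oxopropanamide | COc1c(Br)cc(C(=O)CC(=O)N(C)OC)cc1CC=C(C)C
F8 | step 14 | 2-methyl-4-(tributylstannyl)but-3-yn-2-ol | CCCC[Sn](CCCC)(CCCC)C#CC(C)(C)O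
F9 | step 14 | (Z)-2-methyl-4-(tributylstannyl)but-3-en-2-ol | CCCC[Sn](CCCC)(CCCC)/C=C\C(C)(C)O
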